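## Structural features

The target is a 2,3-dihydrobenzofuran (ring A benzo, ring B dihydrofuran). C2 carries ring C, a 4-hydroxy-3,5-dimethoxyphenyl group, and C3 carries a CH2O arm. Ring A bears a methoxy group at C7 and an (E)-3-oxyprop-1-enyl chain at C5, and both primary oxygens are acylated by 4-hydroxybenzoic acid. C2 (S) and C3 (R) are adjacent and are the only stereocentres; ring C and the C3 arm are trans, and one (E)-alkene completes the stereochemical content. Three groups are fragile: the benzylic C2–O1 ether, which a para-phenoxide on ring C can open through a quinone methide with loss of the C2 configuration; the cinnamyl ester para to O1, which ionises easily and rules out hydrogenolysis; and the three free phenols. The real difficulty is to fix the absolute and trans-relative configuration at C2/C3 next to an ionisable centre, and to build a tetrasubstituted ring A with oxygen on the adjacent carbons C7a and C7 and carbon on C3a and C5. The key step exploits this pattern: C7a and C7 are read as the two carbons of an alkynyl ether hanging on O1, and C3a, C4, C5 and C6 as the four carbons of a 2,4-disubstituted furan, whose ring oxygen becomes the C7 oxygen. Because O1 is part of the tether, ring B closes in the same event, so C2 and C3 can be set beforehand on an open chain.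

## Logic of the disconnections

**29 ⇒ 28.** The three phenolic O–Si bonds are the last to be broken. Free phenols would compete in the acylation, and the free ring C phenol activates C2 towards ring opening, so all three stay masked until the end. The forward step must cleave them without a long-lived phenoxide and without touching the two esters.

**28 ⇒ 24 + 27 (27 ⇒ 25).** Both acyl C–O bonds are cut together because the two esters carry the same acid. This gives one diol and two equivalents of one acid. The forward step needs both primary hydroxyls free at once and a neutral activation that spares the ionisable cinnamyl position.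

**24 ⇒ 23 ⇒ 22.** The side-chain C=C bond is cut back to an aryl aldehyde and a two-carbon ylide, followed by an ester-to-alcohol adjustment. This reduces the side chain to a one-carbon substituent at C5. The forward steps need E-selectivity and clean 1,2-reduction.

**22 ⇒ 21 ⇒ 20 ⇒ 19.** These are level adjustments: the C5 carbon returns to the alcohol, both primary oxygens to trityl ethers, and the C7 O–CH3 bond is cut. The two primary oxygens can thus pass through the key step in identical form. The forward steps rely on benzylic versus aliphatic selectivity in the oxidation and on 19 having a single free phenol.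

**19 ⇒ 17 (key).** The C3a–C7a and C6–C7 bonds are cut. Ring A falls apart into a furan (C3a, C4, C5, C6 and the oxygen that ends on C7) and a terminal alkynyl ether (C7a, C7) on O1, and ring B opens at the same time. What remains is an acyclic chain with the two stereocentres. The forward step must attack the oxygen-bearing alkyne carbon and must not ionise the benzylic C–O bond.

**17 ⇒ 14.** The O–C(sp) bond is cut; the two carbons come from a chlorinated C2 alkene. This step dictates the protecting groups. The potassium alkoxide of 14 would take a silyl group from the neighbouring primary oxygen by 1,5-transfer, so both primary oxygens carry trityl groups, which cannot migrate and later fall to mild acid. The ring C phenol carries the bulky triisopropylsilyl group, which resists alkoxide, n-BuLi and the later carbonate methylation better than a smaller silyl group.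

**14 ⇒ 13 ⇒ 12.** Trityl removal and reduction trace both primary carbons to carbonyl groups: the imide carbonyl and the furan ester. One reduction then serves both and returns the auxiliary.

**12 ⇒ 7 + 9 (9 ⇒ 8).** The C2–C3 bond is cut as an aldol bond. This is the only stereo-determining step; it needs syn selectivity and the facial sense given by 5.

**7 ⇒ 4 + 5; 4 ⇒ 3 ⇒ 1 + 2.** The N-acyl bond and the furan C–CH2 bond are cut, leading to bought pieces. The forward coupling needs a zinc enolate that tolerates the furan ester.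

## Other disconnections considered

**Alternative 1:** The cut is C3–C3a, with the C3 carboxyl carbon traced to the carbonyl carbon of chromanone A2. PhI(OAc)2 (trivalent iodine) with H2SO4 in HC(OMe)3 would iodinate the enol ether of A2 at C3; ring A would then shift from the carbonyl carbon to C3, contracting the pyranone to ring B and giving A1.
- In favour: ring A is bought with O1, the C7 methoxy group and a C5 bromide (a Heck handle) in place. The trans relationship follows from the migration and is reinforced by the epimerisable ester. C3 arrives one reduction away from the CH2O arm.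
- Against: the absolute configuration rests on the single stereocentre of A2. 2-Aryl chromanones lose it by reversible retro-oxa-Michael opening, which the strongly acidic medium and the electron-rich ring C both favour. Ring C, the better migrating group, could shift from C2 to C3 in place of ring A, and dehydrogenation of A2 is a further drain. The benzyl ether would have to be exchanged before the cinnamyl ester appears.
- Comparison: in step count and in using a purchased arene this plan is better than the chosen one. In relative configuration it is its equal. In security of the absolute configuration and in chemoselectivity of the key event it is weaker, since the chosen plan sets both centres with an auxiliary and never breaks their bonds.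

**Alternative 2:** The cuts are O1–C2 and C2–C3, a (4+1) annulation. Cs2CO3 would eliminate sulfinate from A4 to give quinone methide A6 and deprotonate sulfonium salt A5. The ylide carbon would add to the exocyclic carbon of A6, and the phenoxide would displace the thiolane at C2 to give A3.
- In favour: this is the most convergent plan. Rings A and C come from two bought arenes, and ring B and both stereocentres arise in one operation. Trans geometry follows from anti addition and invertive closure. A3 already holds the C7 methoxy group and a C5 bromide.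
- Against: A6 bears a CH2OSi group on its exocyclic carbon, so proton shift or loss of silanolate would compete with ylide addition. The absolute configuration would depend on a stoichiometric chiral sulfide acting on a very electron-rich, semi-stabilised benzyl ylide, where reversible betaine formation can erode the facial preference.
- Comparison: in convergence and step economy it is better than the chosen plan. In control of the trans relationship it is its equal. In predictability of the absolute configuration it is weaker than an auxiliary aldol. Both plans pass through one sensitive species (A6 there, 17 here).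

**Alternative 3:** The cuts are C3–C3a and O1–C7a. Pd(OAc)2 (divalent palladium), a triarylphosphine, norbornene and Cs2CO3 would couple A8 with cis-epoxide A9. The aryl–norbornyl palladacycle formed by C–H activation at the future C3a would open A9 at the CH2O-bearing carbon with inversion; norbornene would be extruded and C7a–O1 reductive elimination would give A7.
- In favour: this is the shortest plan. Ring A is bought with the C5 ester and the C7 methoxy group, which is also the ortho substituent this chemistry needs. The event is stereospecific (cis-epoxide to trans product), and both centres are encoded in the substrate.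
- Against: the palladacycle would have to attack the non-benzylic carbon of a 2,3-disubstituted aryl epoxide, against the electronic bias towards the benzylic carbon. Internal epoxides are far slower than terminal ones in this manifold, so rearrangement of A9 could win. Enantiopure A9 needs a Z-alkene and a reagent-controlled epoxidation.
- Comparison: in step economy it is better than the chosen plan. In stereospecificity it is its equal in principle. In regiochemical security it is weaker, because in the chosen plan the polarisation of the alkynyl ether dictates both ring closures.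

The chosen plan is the longest of the four and builds an arene that could be bought. Its merit is that both stereocentres come from a well-understood auxiliary aldol and that the oxygen pattern of ring A cannot come out wrong.

Key step: step 9

Assumption: 1 and the ether solution of 2 are purchased reagents.

Remark: the (1S,2R) syn arrangement of 17 maps without change onto (2S,3R)-trans in 19, and the 2,4-substitution of the furan places the carbon arm at C5.

## Route

Step 1
Reactants: 1 methyl 5-bromofuran-3-carboxylate; 2 (2-tert-butoxy-2-oxoethyl)zinc bromide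
Product: 3 methyl 5-(2-tert-butoxy-2-oxoethyl)furan-3-carboxylate
Conditions: Pd2(dba)3 (2 mol%), XPhos (8 mol%), THF, 50 °C
Reagents that add atoms: none
Why: Negishi coupling of a Reformatsky zinc enolate: zerovalent palladium inserts into the C–Br bond of the ester-activated furan, and transmetallation and reductive elimination form the C(sp2)–C(sp3) bond; the mild zinc enolate leaves both esters alone.

Step 2
Reactants: 3 methyl 5-(2-tert-butoxy-2-oxoethyl)furan-3-carboxylate
Product: 4 [4-(methoxycarbonyl)furan-2-yl]acetic acid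
Conditions: TFA/CH2Cl2 (1:3), 0 °C → rt
Reagents that add atoms: none
Why: Acidolysis of the tert-butyl ester with loss of isobutene; the methyl ester and the ester-deactivated furan are stable to TFA.

Step 3
Reactants: 4 [4-(methoxycarbonyl)furan-2-yl]acetic acid; 5 (4S)-4-benzyl-1,3-oxazolidin-2-one
Product: 7 methyl 5-{2-[(4S)-4-benzyl-2-oxo-1,3-oxazolidin-3-yl]-2-oxoethyl}furan-3-carboxylate, via mixed pivalic anhydride 6 (not isolated)
Conditions: PivCl, Et3N, THF, −20 °C; then 5, LiCl, rt
Reagents that add atoms: none
Why: N-Acylation of the oxazolidinone through a mixed anhydride; the LiCl/Et3N-activated auxiliary attacks the less hindered arylacetyl carbonyl of 6.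

Step 4
Reactants: 8 syringaldehyde (4-hydroxy-3,5-dimethoxybenzaldehyde)
Product: 9 3,5-dimethoxy-4-(triisopropylsilyloxy)benzaldehyde
Conditions: TIPSCl, imidazole, DMF, rt
Reagents that add atoms: triisopropylsilyl chloride CC(C)[Si](Cl)(C(C)C)C(C)C
Why: Silyl ether formation on the phenol; the flanked aryl triisopropylsilyl ether is expected to survive KH, n-BuLi and K2CO3/MeI and to fall to fluoride at the end.

Step 5
Reactants: 7 methyl 5-{2-[(4S)-4-benzyl-2-oxo-1,3-oxazolidin-3-yl]-2-oxoethyl}furan-3-carboxylate; 9 3,5-dimethoxy-4-(triisopropylsilyloxy)benzaldehyde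
Product: 12 methyl 5-[(2R,3S)-1-[(4S)-4-benzyl-2-oxo-1,3-oxazolidin-3-yl]-3-[3,5-dimethoxy-4-(triisopropylsilyloxy)phenyl]-3-hydroxy-1-oxopropan-2-yl]furan-3-carboxylate, via (Z)-dibutylboron enolate 10 (not isolated), via dibutylboron aldolate 11 (not isolated)
Conditions: Bu2BOTf, i-Pr2NEt, CH2Cl2, 0 °C; then 9, −78 → 0 °C; pH 7 buffer, MeOH, H2O2, 0 °C
Reagents that add atoms: none
Why: Evans syn-aldol: the (Z)-boron enolate 10 reacts through a closed chair (Zimmerman–Traxler) transition state in which the dipole-opposed auxiliary exposes the face away from its benzyl group. The aryl-bearing carbinol carbon (future C2) is therefore set S and the furyl-bearing carbon (future C3) R, syn to each other; arylacetyl imides are established substrates for this reaction.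

Step 6
Reactants: 12 methyl 5-[(2R,3S)-1-[(4S)-4-benzyl-2-oxo-1,3-oxazolidin-3-yl]-3-[3,5-dimethoxy-4-(triisopropylsilyloxy)phenyl]-3-hydroxy-1-oxopropan-2-yl]furan-3-carboxylate
Product: 13 (1S,2R)-1-[3,5-dimethoxy-4-(triisopropylsilyloxy)phenyl]-2-[4-(hydroxymethyl)furan-2-yl]propane-1,3-diol
Conditions: LiBH4, MeOH (5 equiv), THF, 0 °C → 45 °C
Reagents that add atoms: none
Why: Reductive cleavage of the auxiliary by hydride attack on the exocyclic imide carbonyl at 0 °C, followed on warming by reduction of the furan ester with methanol-activated borohydride; once the imide is gone the stereocentres can no longer epimerise or undergo retro-aldol cleavage.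

Step 7
Reactants: 13 (1S,2R)-1-[3,5-dimethoxy-4-(triisopropylsilyloxy)phenyl]-2-[4-(hydroxymethyl)furan-2-yl]propane-1,3-diol
Product: 14 (1S,2R)-1-[3,5-dimethoxy-4-(triisopropylsilyloxy)phenyl]-3-(trityloxy)-2-[4-(trityloxymethyl)furan-2-yl]propan-1-ol
Conditions: TrCl (2.3 equiv), Et3N, DMAP (cat.), CH2Cl2, rt
Reagents that add atoms: trityl chloride ClC(c1ccccc1)(c1ccccc1)c1ccccc1
Why: Tritylation is sterically selective for primary hydroxyls, so the hindered benzylic secondary alcohol stays free; trityl ethers cannot migrate to the alkoxide of the next step as a silyl group could.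

Step 8
Reactants: 14 (1S,2R)-1-[3,5-dimethoxy-4-(triisopropylsilyloxy)phenyl]-3-(trityloxy)-2-[4-(trityloxymethyl)furan-2-yl]propan-1-ol
Product: 17 2-[(1S,2R)-1-[3,5-dimethoxy-4-(triisopropylsilyloxy)phenyl]-1-(ethynyloxy)-3-(trityloxy)propan-2-yl]-4-(trityloxymethyl)furan, via (E)-1,2-dichlorovinyl ether 15 (not isolated), via lithium acetylide 16 (not isolated)
Conditions: KH, THF, 0 °C; Cl2C=CHCl, −50 °C → rt; then n-BuLi (2.5 equiv), −78 → −40 °C; MeOH, −78 °C
Reagents that add atoms: trichloroethylene ClC=C(Cl)Cl
Why: Alkynyl ether synthesis from trichloroethylene: the potassium alkoxide adds to dichloroacetylene formed in the flask to give 15; n-BuLi then eliminates HCl and exchanges the remaining chlorine for lithium to give 16, which methanol protonates. The carbinol C–O bond is never broken, so its configuration is kept; 17 is kept cold, passed through amine-deactivated silica and used at once.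

Step 9
Reactants: 17 2-[(1S,2R)-1-[3,5-dimethoxy-4-(triisopropylsilyloxy)phenyl]-1-(ethynyloxy)-3-(trityloxy)propan-2-yl]-4-(trityloxymethyl)furan
Product: 19 (2S,3R)-2-[3,5-dimethoxy-4-(triisopropylsilyloxy)phenyl]-3,5-bis(trityloxymethyl)-2,3-dihydro-1-benzofuran-7-ol, via arene oxide 18 (not isolated)
Conditions: Ph3PAuNTf2 (3 mol%, monovalent gold), CH2Cl2, 0 °C → rt
Reagents that add atoms: none
Why: Ph3PAu+ binds the alkynyl ether, whose oxygen polarises the triple bond so that the oxygen-bearing carbon (future C7a) is the electrophilic end; furan C2 (future C3a) attacks it in a 5-exo-dig closure of ring B (O1, C2, C3, C3a, C7a) and gives a cyclopropyl gold carbenoid with the carbene on the former terminal carbon (future C7). Cleavage of the furan C2–O bond then unravels the furan to a dienal carbenoid, the aldehyde oxygen adds to the carbenoid carbon with release of the gold fragment, and the oxepine so formed closes by a 6π disrotatory electrocyclisation to arene oxide 18, which creates the C6–C7 bond and with it ring A. Opening of 18 at C6–O, the direction in which the positive charge is delocalised onto C7a and stabilised by O1, and loss of the C7 proton leave the former furan oxygen on C7 as the phenol. The closest known reaction type is the gold-catalysed intramolecular furan–alkyne phenol synthesis in its variant with oxygen-tethered alkynyl ethers, which gives 2,3-dihydrobenzofuran-7-ols. No stereocentre is formed: C2 and C3 come from the aldol and none of their bonds takes part, while the two stereocentres of 18 vanish on aromatisation. The step needs attack at the oxygen-bearing alkyne carbon, which the ynol ether polarisation and the three-atom tether secure, and regioselective opening of 18, which O1 secures. It also needs alkyne activation to outrun ionisation of the benzylic C–O bond, for which the acid-free conditions at 0 °C, the silyl rather than alkyl ether on ring C and the nucleophilic 2-alkylfuran are relied on.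

Step 10
Reactants: 19 (2S,3R)-2-[3,5-dimethoxy-4-(triisopropylsilyloxy)phenyl]-3,5-bis(trityloxymethyl)-2,3-dihydro-1-benzofuran-7-ol
Product: 20 (2S,3R)-2-[3,5-dimethoxy-4-(triisopropylsilyloxy)phenyl]-7-methoxy-3,5-bis(trityloxymethyl)-2,3-dihydro-1-benzofuran
Conditions: MeI, K2CO3, acetone, rt
Reagents that add atoms: iodomethane CI
Why: Williamson O-methylation of the only free phenol; the hindered aryl triisopropylsilyl ether is expected to hold under anhydrous carbonate, so ring C is not methylated.

Step 11
Reactants: 20 (2S,3R)-2-[3,5-dimethoxy-4-(triisopropylsilyloxy)phenyl]-7-methoxy-3,5-bis(trityloxymethyl)-2,3-dihydro-1-benzofuran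
Product: 21 [(2S,3R)-2-[3,5-dimethoxy-4-(triisopropylsilyloxy)phenyl]-7-methoxy-2,3-dihydro-1-benzofuran-3,5-diyl]dimethanol
Conditions: CSA (0.2 equiv), MeOH/CH2Cl2 (1:1), 0 °C → rt
Reagents that add atoms: none
Why: Acid-catalysed solvolysis of both trityl ethers through the trityl cation, which methanol traps; aryl silyl ethers and the alkoxybenzyl-type C–O bonds at C2 and C5 do not ionise under this mild acid.

Step 12
Reactants: 21 [(2S,3R)-2-[3,5-dimethoxy-4-(triisopropylsilyloxy)phenyl]-7-methoxy-2,3-dihydro-1-benzofuran-3,5-diyl]dimethanol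
Product: 22 (2S,3R)-2-[3,5-dimethoxy-4-(triisopropylsilyloxy)phenyl]-3-(hydroxymethyl)-7-methoxy-2,3-dihydro-1-benzofuran-5-carbaldehyde
Conditions: MnO2 (activated, excess), CH2Cl2, rt
Reagents that add atoms: none
Why: MnO2 oxidation is selective for the benzylic alcohol at C5; the saturated primary alcohol on the C3 arm is not oxidised.

Step 13
Reactants: 22 (2S,3R)-2-[3,5-dimethoxy-4-(triisopropylsilyloxy)phenyl]-3-(hydroxymethyl)-7-methoxy-2,3-dihydro-1-benzofuran-5-carbaldehyde
Product: 23 ethyl (2E)-3-[(2S,3R)-2-[3,5-dimethoxy-4-(triisopropylsilyloxy)phenyl]-3-(hydroxymethyl)-7-methoxy-2,3-dihydro-1-benzofuran-5-yl]prop-2-enoate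
Conditions: Ph3P=CHCO2Et, toluene, 80 °C
Reagents that add atoms: ethyl (triphenylphosphoranylidene)acetate CCOC(=O)C=P(c1ccccc1)(c1ccccc1)c1ccccc1
Why: Wittig olefination with a stabilised ylide, which gives the (E)-enoate from aromatic aldehydes and needs no base, so the free hydroxyl is tolerated.

Step 14
Reactants: 23 ethyl (2E)-3-[(2S,3R)-2-[3,5-dimethoxy-4-(triisopropylsilyloxy)phenyl]-3-(hydroxymethyl)-7-methoxy-2,3-dihydro-1-benzofuran-5-yl]prop-2-enoate
Product: 24 (2E)-3-[(2S,3R)-2-[3,5-dimethoxy-4-(triisopropylsilyloxy)phenyl]-3-(hydroxymethyl)-7-methoxy-2,3-dihydro-1-benzofuran-5-yl]prop-2-en-1-ol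
Conditions: i-Bu2AlH (4 equiv), CH2Cl2, −78 → −40 °C
Reagents that add atoms: none
Why: 1,2-Reduction of the enoate to the allylic alcohol by an electrophilic aluminium hydride at low temperature; the alkene geometry and the aryl silyl ether are untouched.

Step 15
Reactants: 25 4-hydroxybenzoic acid
Product: 27 4-(tert-butyldimethylsilyloxy)benzoic acid, via silyl ester 26 (not isolated)
Conditions: TBSCl (2.4 equiv), imidazole, DMF, rt; then AcOH/THF/H2O, rt
Reagents that add atoms: tert-butyldimethylsilyl chloride CC(C)(C)[Si](C)(C)Cl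
Why: Persilylation followed by selective hydrolysis of the silyl ester, which is far more labile to aqueous acid than the aryl silyl ether.

Step 16
Reactants: 24 (2E)-3-[(2S,3R)-2-[3,5-dimethoxy-4-(triisopropylsilyloxy)phenyl]-3-(hydroxymethyl)-7-methoxy-2,3-dihydro-1-benzofuran-5-yl]prop-2-en-1-ol; 27 4-(tert-butyldimethylsilyloxy)benzoic acid
Product: 28 (2E)-3-[(2S,3R)-3-{[4-(tert-butyldimethylsilyloxy)benzoyl]oxymethyl}-2-[3,5-dimethoxy-4-(triisopropylsilyloxy)phenyl]-7-methoxy-2,3-dihydro-1-benzofuran-5-yl]prop-2-en-1-yl 4-(tert-butyldimethylsilyloxy)benzoate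
Conditions: 27 (2.5 equiv), EDC·HCl, DMAP, CH2Cl2, 0 °C → rt
Reagents that add atoms: none
Why: Steglich esterification of both primary alcohols in one operation; the neutral carbodiimide/DMAP conditions avoid ionisation of the oxygen-activated cinnamyl position.

Step 17
Reactants: 28 (2E)-3-[(2S,3R)-3-{[4-(tert-butyldimethylsilyloxy)benzoyl]oxymethyl}-2-[3,5-dimethoxy-4-(triisopropylsilyloxy)phenyl]-7-methoxy-2,3-dihydro-1-benzofuran-5-yl]prop-2-en-1-yl 4-(tert-butyldimethylsilyloxy)benzoate
Product: 29 quiquesetinerviusin B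
Conditions: TBAF (4 equiv), AcOH (5 equiv), THF, 0 °C → rt
Reagents that add atoms: none
Why: Fluoride-mediated cleavage of the three aryl silyl ethers; the acetic acid buffer protonates each phenoxide as it forms, so neither quinone methide opening of ring B nor acyl transfer should set in.

## Compound list

1 | methyl 5-bromofuran-3-carboxylate | COC(=O)c1coc(Br)c1 | starting material
2 | (2-tert-butoxy-2-oxoethyl)zinc bromide | CC(C)(C)OC(=O)C[Zn]Br | starting material
3 | methyl 5-(2-tert-butoxy-2-oxoethyl)furan-3-carboxylate | COC(=O)c1coc(CC(=O)OC(C)(C)C)c1 | intermediate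
4 | [4-(methoxycarbonyl)furan-2-yl]acetic acid | COC(=O)c1coc(CC(=O)O)c1 | intermediate
5 | (4S)-4-benzyl-1,3-oxazolidin-2-one | O=C1N[C@@H](Cc2ccccc2)CO1 | starting material
6 | [4-(methoxycarbonyl)furan-2-yl]acetic pivalic anhydride (formed in the flask) | COC(=O)c1coc(CC(=O)OC(=O)C(C)(C)C)c1 | intermediate
7 | methyl 5-{2-[(4S)-4-benzyl-2-oxo-1,3-oxazolidin-3-yl]-2-oxoethyl}furan-3-carboxylate | COC(=O)c1coc(CC(=O)N2C(=O)OC[C@@H]2Cc2ccccc2)c1 | intermediate
8 | syringaldehyde (4-hydroxy-3,5-dimethoxybenzaldehyde) | COc1cc(C=O)cc(OC)c1O | starting material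
9 | 3,5-dimethoxy-4-(triisopropylsilyloxy)benzaldehyde | COc1cc(C=O)cc(OC)c1O[Si](C(C)C)(C(C)C)C(C)C | intermediate
10 | (Z)-dibutylboron enolate of 7 (formed in the flask) | CCCCB(CCCC)O/C(=C\c1cc(C(=O)OC)co1)N1C(=O)OC[C@@H]1Cc1ccccc1 | intermediate
11 | O-dibutylboryl aldolate of 12 (formed in the flask) | COc1cc([C@@H](OB(CCCC)CCCC)[C@@H](C(=O)N2C(=O)OC[C@@H]2Cc2ccccc2)c2cc(C(=O)OC)co2)cc(OC)c1O[Si](C(C)C)(C(C)C)C(C)C | intermediate
12 | methyl 5-[(2R,3S)-1-[(4S)-4-benzyl-2-oxo-1,3-oxazolidin-3-yl]-3-[3,5-dimethoxy-4-(triisopropylsilyloxy)phenyl]-3-hydroxy-1-oxopropan-2-yl]furan-3-carboxylate | COc1cc([C@@H](O)[C@@H](C(=O)N2C(=O)OC[C@@H]2Cc2ccccc2)c2cc(C(=O)OC)co2)cc(OC)c1O[Si](C(C)C)(C(C)C)C(C)C | intermediate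
13 | (1S,2R)-1-[3,5-dimethoxy-4-(triisopropylsilyloxy)phenyl]-2-[4-(hydroxymethyl)furan-2-yl]propane-1,3-diol | COc1cc([C@@H](O)[C@@H](CO)c2cc(CO)co2)cc(OC)c1O[Si](C(C)C)(C(C)C)C(C)C | intermediate
14 | (1S,2R)-1-[3,5-dimethoxy-4-(triisopropylsilyloxy)phenyl]-3-(trityloxy)-2-[4-(trityloxymethyl)furan-2-yl]propan-1-ol | COc1cc([C@@H](O)[C@@H](COC(c2ccccc2)(c2ccccc2)c2ccccc2)c2cc(COC(c3ccccc3)(c3ccccc3)c3ccccc3)co2)cc(OC)c1O[Si](C(C)C)(C(C)C)C(C)C | intermediate
15 | (E)-1,2-dichlorovinyl ether of 14 (formed in the flask) | COc1cc([C@@H](O/C(Cl)=C\Cl)[C@@H](COC(c2ccccc2)(c2ccccc2)c2ccccc2)c2cc(COC(c3ccccc3)(c3ccccc3)c3ccccc3)co2)cc(OC)c1O[Si](C(C)C)(C(C)C)C(C)C | intermediate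
16 | lithium acetylide of 17 (formed in the flask) | COc1cc([C@@H](OC#C[Li])[C@@H](COC(c2ccccc2)(c2ccccc2)c2ccccc2)c2cc(COC(c3ccccc3)(c3ccccc3)c3ccccc3)co2)cc(OC)c1O[Si](C(C)C)(C(C)C)C(C)C | intermediate
17 | 2-[(1S,2R)-1-[3,5-dimethoxy-4-(triisopropylsilyloxy)phenyl]-1-(ethynyloxy)-3-(trityloxy)propan-2-yl]-4-(trityloxymethyl)furan | COc1cc([C@@H](OC#C)[C@@H](COC(c2ccccc2)(c2ccccc2)c2ccccc2)c2cc(COC(c3ccccc3)(c3ccccc3)c3ccccc3)co2)cc(OC)c1O[Si](C(C)C)(C(C)C)C(C)C | intermediate
18 | 6,7-arene oxide of the (2S,3R)-cyclised skeleton (formed in the flask; configuration at C6 and C7 undefined and lost on aromatisation) | COc1cc([C@H]2OC3=C([C@@H]2COC(c2ccccc2)(c2ccccc2)c2ccccc2)C=C(COC(c2ccccc2)(c2ccccc2)c2ccccc2)C4OC34)cc(OC)c1O[Si](C(C)C)(C(C)C)C(C)C | intermediate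
19 | (2S,3R)-2-[3,5-dimethoxy-4-(triisopropylsilyloxy)phenyl]-3,5-bis(trityloxymethyl)-2,3-dihydro-1-benzofuran-7-ol | COc1cc([C@H]2Oc3c(O)cc(COC(c4ccccc4)(c4ccccc4)c4ccccc4)cc3[C@@H]2COC(c2ccccc2)(c2ccccc2)c2ccccc2)cc(OC)c1O[Si](C(C)C)(C(C)C)C(C)C | intermediate
20 | (2S,3R)-2-[3,5-dimethoxy-4-(triisopropylsilyloxy)phenyl]-7-methoxy-3,5-bis(trityloxymethyl)-2,3-dihydro-1-benzofuran | COc1cc([C@H]2Oc3c(OC)cc(COC(c4ccccc4)(c4ccccc4)c4ccccc4)cc3[C@@H]2COC(c2ccccc2)(c2ccccc2)c2ccccc2)cc(OC)c1O[Si](C(C)C)(C(C)C)C(C)C | intermediate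
21 | [(2S,3R)-2-[3,5-dimethoxy-4-(triisopropylsilyloxy)phenyl]-7-methoxy-2,3-dihydro-1-benzofuran-3,5-diyl]dimethanol | COc1cc([C@H]2Oc3c(OC)cc(CO)cc3[C@@H]2CO)cc(OC)c1O[Si](C(C)C)(C(C)C)C(C)C | intermediate
22 | (2S,3R)-2-[3,5-dimethoxy-4-(triisopropylsilyloxy)phenyl]-3-(hydroxymethyl)-7-methoxy-2,3-dihydro-1-benzofuran-5-carbaldehyde | COc1cc([C@H]2Oc3c(OC)cc(C=O)cc3[C@@H]2CO)cc(OC)c1O[Si](C(C)C)(C(C)C)C(C)C | intermediate
23 | ethyl (2E)-3-[(2S,3R)-2-[3,5-dimethoxy-4-(triisopropylsilyloxy)phenyl]-3-(hydroxymethyl)-7-methoxy-2,3-dihydro-1-benzofuran-5-yl]prop-2-enoate | COc1cc([C@H]2Oc3c(OC)cc(/C=C/C(=O)OCC)cc3[C@@H]2CO)cc(OC)c1O[Si](C(C)C)(C(C)C)C(C)C | intermediate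
24 | (2E)-3-[(2S,3R)-2-[3,5-dimethoxy-4-(triisopropylsilyloxy)phenyl]-3-(hydroxymethyl)-7-methoxy-2,3-dihydro-1-benzofuran-5-yl]prop-2-en-1-ol | COc1cc([C@H]2Oc3c(OC)cc(/C=C/CO)cc3[C@@H]2CO)cc(OC)c1O[Si](C(C)C)(C(C)C)C(C)C | intermediate
25 | 4-hydroxybenzoic acid | OC(=O)c1ccc(O)cc1 | starting material
26 | tert-butyldimethylsilyl 4-(tert-butyldimethylsilyloxy)benzoate (formed in the flask) | CC(C)(C)[Si](C)(C)OC(=O)c1ccc(O[Si](C)(C)C(C)(C)C)cc1 | intermediate
27 | 4-(tert-butyldimethylsilyloxy)benzoic acid | CC(C)(C)[Si](C)(C)Oc1ccc(C(=O)O)cc1 | intermediate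
28 | (2E)-3-[(2S,3R)-3-{[4-(tert-butyldimethylsilyloxy)benzoyl]oxymethyl}-2-[3,5-dimethoxy-4-(triisopropylsilyloxy)phenyl]-7-methoxy-2,3-dihydro-1-benzofuran-5-yl]prop-2-en-1-yl 4-(tert-butyldimethylsilyloxy)benzoate | COc1cc([C@H]2Oc3c(OC)cc(/C=C/COC(=O)c4ccc(O[Si](C)(C)C(C)(C)C)cc4)cc3[C@@H]2COC(=O)c2ccc(O[Si](C)(C)C(C)(C)C)cc2)cc(OC)c1O[Si](C(C)C)(C(C)C)C(C)C | intermediate
29 | quiquesetinerviusin B, (2E)-3-[(2S,3R)-2-(4-hydroxy-3,5-dimethoxyphenyl)-3-[(4-hydroxybenzoyl)oxymethyl]-7-methoxy-2,3-dihydro-1-benzofuran-5-yl]prop-2-en-1-yl 4-hydroxybenzoate | COc1cc([C@H]2Oc3c(OC)cc(/C=C/COC(=O)c4ccc(O)cc4)cc3[C@@H]2COC(=O)c2ccc(O)cc2)cc(OC)c1O | target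

## Step count and risk

Total step count: 17. Longest linear sequence: 15 steps (steps 1–3, 5–14, 16 and 17, from 1).

**Step 9 (key step).** The most likely failure is heterolysis of the benzylic C–O bond of 17 under the Lewis-acidic gold complex or traces of acid. The alkynyloxy group would then be lost through the para-silyloxybenzyl cation before the furan can attack; hydration of the alkynyl ether by adventitious water is the second drain. The tether is also fully substituted and hindered, and has not been tried in this reaction.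

The fallback buys ring A and closes ring B by ionisation at C2. It sets out from 2, 5 and 9 and rejoins the route at 21. Methyl 3-bromo-4-hydroxy-5-methoxybenzoate F1 is O-allylated (allyl bromide, K2CO3) to methyl 3-bromo-5-methoxy-4-(prop-2-en-1-yloxy)benzoate F2. F2 is coupled with 2 under the conditions of step 1 to the tert-butyl arylacetate F3. TFA gives the arylacetic acid F4, which is joined to 5 (DCC, DMAP) as imide F5. The boron aldol of F5 with 9 under the conditions of step 5 should give the syn adduct F6. LiBH4 at 0 °C removes the auxiliary without reducing the electron-rich benzoate and gives diol F7. Deallylation (Pd(PPh3)4, morpholine) frees the phenol F8. A trace of acid (BF3·OEt2, CH2Cl2, low temperature) then ionises the para-silyloxybenzylic alcohol, and the phenol should close ring B on the face away from the C3 arm to give the trans ester F9. Reduction of F9 with i-Bu2AlH gives 21.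

**Step 8.** The benzylic alkynyl ether may be lost while it is made or isolated. The hindered potassium alkoxide may add slowly to dichloroacetylene and decompose instead, and benzyl alkynyl ethers rearrange sigmatropically or expel ketene on warming.

The fallback avoids the free alkoxide. It sets out from 14 and returns at 17. Formylation (formic acid, DCC, DMAP) gives the formate F10. Dichloromethylenation of the formyl group (PPh3, CCl4, THF, 60 °C) gives the 2,2-dichlorovinyl ether F11. n-BuLi at −78 °C converts F11 into the lithium acetylide 16, which methanol protonates to 17.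

**Step 6.** Two things can go wrong. The furan ester may be reduced incompletely at a temperature the rest of the molecule tolerates, or the β-alkoxide may undergo retro-aldol cleavage before the imide is reduced if the mixture is warmed too early.

The fallback splits the reduction between two reagents. It sets out from 12 and returns at 13. LiBH4 at 0 °C cleaves only the imide and gives the diol ester F12. i-Bu2AlH in CH2Cl2 at −78 °C then reduces the furan ester of F12 to 13.

**Step 17.** Fluoride generates the ring C phenoxide para to C2. If it is not protonated quickly, ring B can open through a quinone methide and reclose with loss of the C2 configuration. The basic medium can also move or remove the acyl groups, especially at the cinnamyl position.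

The fallback frees the ring C phenol last and under acidic fluoride. It sets out from 24 and returns at 29. Steglich esterification of 24 with commercial 4-acetoxybenzoic acid gives the bis(4-acetoxybenzoate) F13. Hydrazine acetate in DMF removes the two aryl acetates while ring C is still silylated and gives the bis(4-hydroxybenzoate) F14. HF·pyridine in THF/pyridine at 0 °C then cleaves the triisopropylsilyl ether of F14 to 29.

## Further compounds

F1 | step 9 | methyl 3-bromo-4-hydroxy-5-methoxybenzoate | COC(=O)c1cc(Br)c(O)c(OC)c1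
F2 | step 9 | methyl 3-bromo-5-methoxy-4-(prop-2-en-1-yloxy)benzoate | COC(=O)c1cc(Br)c(OCC=C)c(OC)c1
F3 | step 9 | methyl 3-(2-tert-butoxy-2-oxoethyl)-5-methoxy-4-(prop-2-en-1-yloxy)benzoate | COC(=O)c1cc(CC(=O)OC(C)(C)C)c(OCC=C)c(OC)c1
F4 | step 9 | [3-methoxy-5-(methoxycarbonyl)-2-(prop-2-en-1-yloxy)phenyl]acetic acid | COC(=O)c1cc(CC(=O)O)c(OCC=C)c(OC)c1
F5 | step 9 | methyl 3-{2-[(4S)-4-benzyl-2-oxo-1,3-oxazolidin-3-yl]-2-oxoethyl}-5-methoxy-4-(prop-2-en-1-yloxy)benzoate | COC(=O)c1cc(CC(=O)N2C(=O)OC[C@@H]2Cc2ccccc2)c(OCC=C)c(OC)c1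
F6 | step 9 | methyl 3-[(2S,3S)-1-[(4S)-4-benzyl-2-oxo-1,3-oxazolidin-3-yl]-3-[3,5-dimethoxy-4-(triisopropylsilyloxy)phenyl]-3-hydroxy-1-oxopropan-2-yl]-5-methoxy-4-(prop-2-en-1-yloxy)benzoate | COc1cc([C@@H](O)[C@@H](C(=O)N2C(=O)OC[C@@H]2Cc2ccccc2)c2cc(C(=O)OC)cc(OC)c2OCC=C)cc(OC)c1O[Si](C(C)C)(C(C)C)C(C)C
F7 | step 9 | methyl 3-[(1S,2R)-1-[3,5-dimethoxy-4-(triisopropylsilyloxy)phenyl]-1,3-dihydroxypropan-2-yl]-5-methoxy-4-(prop-2-en-1-yloxy)benzoate | COc1cc([C@@H](O)[C@@H](CO)c2cc(C(=O)OC)cc(OC)c2OCC=C)cc(OC)c1O[Si](C(C)C)(C(C)C)C(C)C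
F8 | step 9 | methyl 3-[(1S,2R)-1-[3,5-dimethoxy-4-(triisopropylsilyloxy)phenyl]-1,3-dihydroxypropan-2-yl]-4-hydroxy-5-methoxybenzoate | COc1cc([C@@H](O)[C@@H](CO)c2cc(C(=O)OC)cc(OC)c2O)cc(OC)c1O[Si](C(C)C)(C(C)C)C(C)C
F9 | step 9 | methyl (2S,3R)-2-[3,5-dimethoxy-4-(triisopropylsilyloxy)phenyl]-3-(hydroxymethyl)-7-methoxy-2,3-dihydro-1-benzofuran-5-carboxylate | COc1cc([C@H]2Oc3c(OC)cc(C(=O)OC)cc3[C@@H]2CO)cc(OC)c1O[Si](C(C)C)(C(C)C)C(C)C
F10 | step 8 | (1S,2R)-1-[3,5-dimethoxy-4-(triisopropylsilyloxy)phenyl]-3-(trityloxy)-2-[4-(trityloxymethyl)furan-2-yl]propyl formate | COc1cc([C@@H](OC=O)[C@@H](COC(c2ccccc2)(c2ccccc2)c2ccccc2)c2cc(COC(c3ccccc3)(c3ccccc3)c3ccccc3)co2)cc(OC)c1O[Si](C(C)C)(C(C)C)C(C)C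
F11 | step 8 | 2-[(1S,2R)-1-(2,2-dichloroethenyloxy)-1-[3,5-dimethoxy-4-(triisopropylsilyloxy)phenyl]-3-(trityloxy)propan-2-yl]-4-(trityloxymethyl)furan | COc1cc([C@@H](OC=C(Cl)Cl)[C@@H](COC(c2ccccc2)(c2ccccc2)c2ccccc2)c2cc(COC(c3ccccc3)(c3ccccc3)c3ccccc3)co2)cc(OC)c1O[Si](C(C)C)(C(C)C)C(C)C
F12 | step 6 | methyl 5-[(1S,2R)-1-[3,5-dimethoxy-4-(triisopropylsilyloxy)phenyl]-1,3-dihydroxypropan-2-yl]furan-3-carboxylate | COc1cc([C@@H](O)[C@@H](CO)c2cc(C(=O)OC)co2)cc(OC)c1O[Si](C(C)C)(C(C)C)C(C)C
F13 | step 17 | (2E)-3-[(2S,3R)-3-{[4-(acetyloxy)benzoyl]oxymethyl}-2-[3,5-dimethoxy-4-(triisopropylsilyloxy)phenyl]-7-methoxy-2,3-dihydro-1-benzofuran-5-yl]prop-2-en-1-yl 4-(acetyloxy)benzoate | COc1cc([C@H]2Oc3c(OC)cc(/C=C/COC(=O)c4ccc(OC(C)=O)cc4)cc3[C@@H]2COC(=O)c2ccc(OC(C)=O)cc2)cc(OC)c1O[Si](C(C)C)(C(C)C)C(C)C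
F14 | step 17 | (2E)-3-[(2S,3R)-2-[3,5-dimethoxy-4-(triisopropylsilyloxy)phenyl]-3-[(4-hydroxybenzoyl)oxymethyl]-7-methoxy-2,3-dihydro-1-benzofuran-5-yl]prop-2-en-1-yl 4-hydroxybenzoate | COc1cc([C@H]2Oc3c(OC)cc(/C=C/COC(=O)c4ccc(O)cc4)cc3[C@@H]2COC(=O)c2ccc(O)cc2)cc(OC)c1O[Si](C(C)C)(C(C)C)C(C)C
A1 | alternative 1 | methyl (2S,3S)-2-[4-(benzyloxy)-3,5-dimethoxyphenyl]-5-bromo-7-methoxy-2,3-dihydro-1-benzofuran-3-carboxylate | COc1cc([C@H]2Oc3c(OC)cc(Br)cc3[C@@H]2C(=O)OC)cc(OC)c1OCc1ccccc1
A2 | alternative 1 | (2S)-2-[4-(benzyloxy)-3,5-dimethoxyphenyl]-6-bromo-8-methoxy-2,3-dihydro-4H-chromen-4-one | COc1cc([C@@H]2CC(=O)c3cc(Br)cc(OC)c3O2)cc(OC)c1OCc1ccccc1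
A3 | alternative 2 | (2S,3R)-5-bromo-2-[4-(tert-butyldimethylsilyloxy)-3,5-dimethoxyphenyl]-3-(tert-butyldimethylsilyloxymethyl)-7-methoxy-2,3-dihydro-1-benzofuran | COc1cc([C@H]2Oc3c(OC)cc(Br)cc3[C@@H]2CO[Si](C)(C)C(C)(C)C)cc(OC)c1O[Si](C)(C)C(C)(C)C
A4 | alternative 2 | 4-bromo-2-[2-(tert-butyldimethylsilyloxy)-1-(4-methylbenzenesulfonyl)ethyl]-6-methoxyphenol | COc1cc(Br)cc(C(CO[Si](C)(C)C(C)(C)C)S(=O)(=O)c2ccc(C)cc2)c1O
A5 | alternative 2 | 1-[4-(tert-butyldimethylsilyloxy)-3,5-dimethoxybenzyl]-trans-2,5-dimethylthiolan-1-ium bromide (sulfide enantiomer to be matched to the required sense; salt drawn without its configuration) | COc1cc(C[S+]2C(C)CCC2C)cc(OC)c1O[Si](C)(C)C(C)(C)C.[Br-]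
A6 | alternative 2 | 4-bromo-6-[2-(tert-butyldimethylsilyloxy)ethylidene]-2-methoxycyclohexa-2,4-dien-1-one | COC1=CC(Br)=CC(=CCO[Si](C)(C)C(C)(C)C)C1=O
A7 | alternative 3 | methyl (2S,3R)-2-[4-(tert-butyldimethylsilyloxy)-3,5-dimethoxyphenyl]-3-(tert-butyldimethylsilyloxymethyl)-7-methoxy-2,3-dihydro-1-benzofuran-5-carboxylate | COc1cc([C@H]2Oc3c(OC)cc(C(=O)OC)cc3[C@@H]2CO[Si](C)(C)C(C)(C)C)cc(OC)c1O[Si](C)(C)C(C)(C)C
A8 | alternative 3 | methyl 4-iodo-3-methoxybenzoate | COC(=O)c1ccc(I)c(OC)c1
A9 | alternative 3 | tert-butyl({(2S,3R)-3-[4-(tert-butyldimethylsilyloxy)-3,5-dimethoxyphenyl]oxiran-2-yl}methoxy)dimethylsilane (cis) | COc1cc([C@H]2O[C@H]2CO[Si](C)(C)C(C)(C)C)cc(OC)c1O[Si](C)(C)C(C)(C)C
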